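**Plan**
1. Target: oxacyclotritriacontan-2-one (dotriacontan-32-olide), one 33-membered ring made of the ester oxygen, the carbonyl C1 and 31 CH2 groups (C2–C32); no stereocentre.
2. Retrosynthesis: (i) put helper unsaturation back at C2=C3/C4=C5 and cut the ring bond C5–C6, giving open-chain 27-iodoheptacosyl (2E)-penta-2,4-dienoate; (ii) cut the ester C1–O bond, giving (2E)-penta-2,4-dienoic acid and 27-iodoheptacosan-1-ol; (iii) cut one CH2–CH2 bond of the C27 chain, giving an undec-10-enyl Grignard reagent and 1,16-dibromohexadecane.
3. Enabling feature: the lactone carbonyl C1 sits exactly four carbons (C2–C5) before the cut, so as a C2=C3–C4=C5 dienoate it makes C5 a vinylogous (δ) radical acceptor. C6 is an ordinary primary carbon that can carry an iodide-derived radical, and the 33-membered ring is strain-free, so closure costs entropy only.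
4. Forward: the C27 chain is joined first (Cu-catalysed alkyl–alkyl coupling), its two ends are differentiated (hydroboration–oxidation, Br to I), the dienoate is attached by esterification, the only ring arises in one radical event, and hydrogenation removes the helper unsaturation.
5. Stereochemistry: none in the target; position and geometry of the C=C left by the ring closure are erased by the final hydrogenation.

Key step: step 5

Remark: locants C1–C32 in the text count along the acid chain from the carbonyl carbon; the ring names (oxacyclotritriacont…) count from the ring oxygen and are therefore one higher.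

**Route**

Step 1
Reactants: 1 11-bromoundec-1-ene; 2 1,16-dibromohexadecane (3 equiv)
Product: 4 27-bromoheptacos-1-ene, via undec-10-en-1-ylmagnesium bromide 3 (not isolated)
Conditions: Mg, THF, 40 °C; then added slowly to 2 (3 equiv), Li2CuCl4 (3 mol%), THF, −10 °C → rt
Reagents that add atoms: none
Why: Copper-catalysed alkyl–alkyl cross-coupling of a primary Grignard reagent with a primary alkyl bromide is a standard way to join saturated chains, the threefold excess of 2 should hold the product at the mono-coupled stage, and the terminal alkene is inert to both reagents.

Step 2
Reactants: 4 27-bromoheptacos-1-ene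
Product: 6 27-bromoheptacosan-1-ol, via 9-(27-bromoheptacosyl)-9-borabicyclo[3.3.1]nonane 5 (not isolated)
Conditions: 9-BBN, THF, 0 °C → rt; then aq. NaOH, H2O2, 0 °C → rt
Reagents that add atoms: hydrogen peroxide, OO
Why: Hydroboration–oxidation with the bulky dialkylborane 9-BBN puts boron, and then oxygen, on the terminal carbon only (anti-Markovnikov), a remote primary bromide tolerates the brief cold alkaline peroxide treatment, and the polar alcohol is now easily freed from leftover 2.

Step 3
Reactants: 6 27-bromoheptacosan-1-ol
Product: 7 27-iodoheptacosan-1-ol
Conditions: NaI (5 equiv), butan-2-one, reflux, dark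
Reagents that add atoms: sodium iodide, [Na+].[I-]
Why: The Finkelstein reaction (SN2 halide exchange driven by precipitation of NaBr) should convert the primary bromide cleanly into the iodide, which is wanted because iodine-atom transfer to a tin radical is fast enough to outrun its addition to the dienoate in step 5.

Step 4
Reactants: 7 27-iodoheptacosan-1-ol; 8 (2E)-penta-2,4-dienoic acid
Product: 9 27-iodoheptacosyl (2E)-penta-2,4-dienoate
Conditions: EDC hydrochloride, DMAP (0.1 equiv), BHT (trace), CH2Cl2, 0 °C → rt, dark
Reagents that add atoms: none
Why: Steglich esterification (carbodiimide activation of the acid, acyl transfer by DMAP) acylates an unhindered primary alcohol at or below room temperature, leaves the primary iodide alone, and the low temperature, darkness and a trace of BHT keep the polymerisable dienoate intact.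

Step 5
Reactants: 9 27-iodoheptacosyl (2E)-penta-2,4-dienoate
Product: 10 (4E)-oxacyclotritriacont-4-en-2-one
Conditions: Bu3SnH (1.3 equiv) and AIBN (0.2 equiv) by syringe pump over 10 h into 9 (1 mM) in degassed PhH, 80 °C; then filtration through KF/silica to remove tin residues
Reagents that add atoms: none
Why: Bu3Sn• abstracts iodine from 9 to give the primary, nucleophilic C6 radical, which adds to the unsubstituted terminus C5 of the dienoate (the δ-carbon, electron-poor by vinylogy with the C1 carbonyl), forming the C5–C6 bond and an ester-conjugated allyl radical over C2–C4; this radical takes hydrogen from Bu3SnH and returns Bu3Sn• to the chain, and the hydridic Sn–H should deliver hydrogen mainly to C2, the electrophilic terminus next to the carbonyl, leaving the C3=C4 bond of 10 in its more stable E form. The closest known reaction type is the tin-hydride-mediated radical macrocyclization of ω-iodoalkyl acrylates by intramolecular Giese addition at high dilution, used here in its vinylogous (1,6) sense on a dienoate, an acceptor class for which δ-selective addition of alkyl radicals is known. The single ring closes in the 33-endo-trig mode, and because the ring is strain-free only entropy has to be paid. No stereocentre is formed, and neither the position nor the geometry of the remaining C=C matters, because hydrogen transfer to C4 would only shift the double bond by one position into conjugation and step 6 saturates it wherever it lies. The step needs cyclization to outrun direct reduction of the C6 radical and addition to a second molecule, which the 1 mM dilution, the slow feed of Bu3SnH and the fast iodine transfer should secure; it needs attack at C5 and not C3, which the unhindered CH2 terminus and the better-stabilized allyl radical should secure.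

Step 6
Reactants: 10 (4E)-oxacyclotritriacont-4-en-2-one
Product: 11 oxacyclotritriacontan-2-one
Conditions: H2 (1 atm), 10% Pd/C, EtOAc/THF, rt
Reagents that add atoms: none
Why: Heterogeneous catalytic hydrogenation saturates the one disubstituted C=C that the ring closure leaves behind, whatever its exact position or geometry, and does not touch a saturated lactone, so the helper unsaturation is removed and the target is reached.

**Compound list**
1 | 11-bromoundec-1-ene | C=CCCCCCCCCCBr | starting material
2 | 1,16-dibromohexadecane | BrCCCCCCCCCCCCCCCCBr | starting material
3 | undec-10-en-1-ylmagnesium bromide | C=CCCCCCCCCC[Mg]Br | intermediate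
4 | 27-bromoheptacos-1-ene | C=CCCCCCCCCCCCCCCCCCCCCCCCCCBr | intermediate
5 | 9-(27-bromoheptacosyl)-9-borabicyclo[3.3.1]nonane | BrCCCCCCCCCCCCCCCCCCCCCCCCCCCB1C2CCCC1CCC2 | intermediate
6 | 27-bromoheptacosan-1-ol | OCCCCCCCCCCCCCCCCCCCCCCCCCCCBr | intermediate
7 | 27-iodoheptacosan-1-ol | OCCCCCCCCCCCCCCCCCCCCCCCCCCCI | intermediate
8 | (2E)-penta-2,4-dienoic acid | C=C/C=C/C(=O)O | starting material
9 | 27-iodoheptacosyl (2E)-penta-2,4-dienoate | C=C/C=C/C(=O)OCCCCCCCCCCCCCCCCCCCCCCCCCCCI | intermediate
10 | (4E)-oxacyclotritriacont-4-en-2-one (β,γ-unsaturated lactone, C3=C4 of the acid chain) | O=C1C/C=C/CCCCCCCCCCCCCCCCCCCCCCCCCCCCO1 | intermediate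
11 | oxacyclotritriacontan-2-one (dotriacontan-32-olide) | O=C1CCCCCCCCCCCCCCCCCCCCCCCCCCCCCCCO1 | target

**Summary**
Total step count: 6. Longest linear sequence: 6 steps (1 → 4 → 6 → 7 → 9 → 10 → 11).

Steps most likely to fail:

Step 5 (ring closure). The C6 radical may be reduced by the hydride, or add to a second molecule, before it finds the diene terminus 27 carbons away. The chain may also stall at the stabilized allyl radical. Fallback: close the same C5–C6 bond by olefin metathesis, setting out from 4. Compound 4 is converted with Mg in THF into heptacos-26-en-1-ylmagnesium bromide F1, which is treated with paraformaldehyde and worked up with dilute HCl to give octacos-27-en-1-ol F2. Steglich esterification of F2 with hex-5-enoic acid (EDC hydrochloride, DMAP, CH2Cl2) gives octacos-27-en-1-yl hex-5-enoate F3. Ring-closing metathesis of F3 with the second-generation Grubbs catalyst (CH2Cl2, 1 mM, reflux) should form C5=C6 with loss of ethene and give oxacyclotritriacont-6-en-2-one F4 as an E/Z mixture. Hydrogenation of F4 under the conditions of step 6 comes back to the route at 11.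

Step 1 (chain coupling). The second C–Br end may couple again, or the Grignard reagent may homocouple, so that the mono-coupled bromide becomes a minor and hard-to-purify part of the mixture. Fallback: use an electrophile with only one bromide, setting out from 3 (made from 1 as in step 1). 16-Bromohexadecan-1-ol is added to 2.2 equiv of 3; the first equivalent is spent on the hydroxyl group and gives bromomagnesium 16-bromohexadecan-1-olate F5. The second equivalent couples with F5 under Li2CuCl4 catalysis (THF, −10 °C → rt) and, after work-up with dilute HCl, gives heptacos-26-en-1-ol F6. Appel bromination of F6 (CBr4, PPh3, CH2Cl2, 0 °C) comes back to the route at 4.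

Step 4 (dienoate installation). The activated dienoic acid may polymerize, take up DMAP in a conjugate addition, or rearrange to the N-acylurea faster than it acylates the waxy alcohol. Fallback: build the diene on the chain after acylation, setting out from 7. Compound 7 is esterified with 2-(diethoxyphosphoryl)acetic acid (EDC hydrochloride, DMAP, CH2Cl2) to give 27-iodoheptacosyl 2-(diethoxyphosphoryl)acetate F7. Horner–Wadsworth–Emmons olefination of F7 with acrolein (K2CO3, THF/H2O, rt) should give the (2E)-dienoate and comes back to the route at 9.

**Further compounds**
F1 | step 5 | heptacos-26-en-1-ylmagnesium bromide | C=CCCCCCCCCCCCCCCCCCCCCCCCCC[Mg]Br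
F2 | step 5 | octacos-27-en-1-ol | C=CCCCCCCCCCCCCCCCCCCCCCCCCCCO
F3 | step 5 | octacos-27-en-1-yl hex-5-enoate | C=CCCCC(=O)OCCCCCCCCCCCCCCCCCCCCCCCCCCC=C
F4 | step 5 | oxacyclotritriacont-6-en-2-one (E/Z mixture, geometry left open) | O=C1CCCC=CCCCCCCCCCCCCCCCCCCCCCCCCCCO1
F5 | step 1 | bromomagnesium 16-bromohexadecan-1-olate | BrCCCCCCCCCCCCCCCCO[Mg]Br
F6 | step 1 | heptacos-26-en-1-ol | C=CCCCCCCCCCCCCCCCCCCCCCCCCCO
F7 | step 4 | 27-iodoheptacosyl 2-(diethoxyphosphoryl)acetate | CCOP(=O)(OCC)CC(=O)OCCCCCCCCCCCCCCCCCCCCCCCCCCCI
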